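**Plan**

1. Retrosynthesis: the pyran ring is cut at O1–C8a and at C2–C3. This takes out acetone (C2, its two methyl groups and O1) and leaves a 2-vinyl-1,4-benzoquinone, which is the 5,8-hydroquinone of the target at the quinone oxidation level.
2. Enabling feature: the free hydroxyls at C5 and C8 are para to each other and flank the ring-fusion bond C4a–C8a. The benzene ring can therefore be carried as a quinone whose C4a=C8a bond, together with a vinyl group on C4a, forms a diene that takes up a C=O unit across C8a and C3; two proton shifts then restore the aromatic hydroquinone and the C3=C4 bond.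
3. The vinylquinone is cut back to 1,2,4-trimethoxybenzene: acyl chain at the carbon between two methoxy groups (directed lithiation, 3-phenylpropanal, oxidation), vinyl group by bromination and Suzuki–Miyaura coupling, quinone by oxidative demethylation of the para-related methoxy pair.
4. Forward order: the benzene ring is bought; side chain, then vinyl group, then quinone; the pyran ring is closed last with acetone, and that step delivers the target directly.
5. Stereochemistry: the target is achiral. The racemic carbinol centre of step 1 is oxidised away in step 2, and the C8a centre of the cycloadduct is lost on aromatisation.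

Key step: step 6

Remark: chromene numbering of the target (O1, C2, C3, C4, C4a, C5, C6, C7, C8, C8a) is used for the atoms in step 6 and in its fallback.

**Route**

Step 1
Reactants: 1 1,2,4-trimethoxybenzene; 2 3-phenylpropanal
Product: 5 3-phenyl-1-(2,3,6-trimethoxyphenyl)propan-1-ol, via aryllithium 3 (not isolated), via lithium alkoxide 4 (not isolated)
Conditions: n-BuLi (1.1 equiv), THF, 0 °C to rt; then 2, −78 °C to 0 °C; then H2O
Reagents that add atoms: none
Why: Directed ortho-metalation, in which the C–H flanked by the methoxy groups at C2 and C4 of 1 is the most acidic and doubly coordinated site for n-BuLi, followed by 1,2-addition of the aryllithium to the aldehyde; the new carbinol centre is racemic and is removed in step 2.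

Step 2
Reactants: 5 3-phenyl-1-(2,3,6-trimethoxyphenyl)propan-1-ol
Product: 6 3-phenyl-1-(2,3,6-trimethoxyphenyl)propan-1-one
Conditions: Dess–Martin periodinane (DMP, 1.3 equiv), CH2Cl2, 0 °C to rt
Reagents that add atoms: none
Why: Dess–Martin oxidation of a secondary benzylic alcohol to the aryl ketone under neutral conditions that should leave the electron-rich ring untouched.

Step 3
Reactants: 6 3-phenyl-1-(2,3,6-trimethoxyphenyl)propan-1-one
Product: 7 1-(3-bromo-2,5,6-trimethoxyphenyl)-3-phenylpropan-1-one
Conditions: NBS (1.05 equiv), MeCN, 0 °C to rt, dark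
Reagents that add atoms: NBS (N-bromosuccinimide), O=C1CCC(=O)N1Br
Why: Electrophilic aromatic bromination, expected at the free position that is ortho to the 6-methoxy group, para to the 2-methoxy group and meta to the acyl group, since the other free position is para to the acyl group and activated by one methoxy group only, and NBS in MeCN should brominate the electron-rich ring much faster than the ketone α-carbon.

Step 4
Reactants: 7 1-(3-bromo-2,5,6-trimethoxyphenyl)-3-phenylpropan-1-one
Product: 8 1-(3-ethenyl-2,5,6-trimethoxyphenyl)-3-phenylpropan-1-one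
Conditions: vinylboronic acid pinacol ester (1.5 equiv), Pd(dppf)Cl2 (5 mol%), K2CO3 (3 equiv), 1,4-dioxane/H2O (4:1), 90 °C
Reagents that add atoms: vinylboronic acid pinacol ester (2-ethenyl-4,4,5,5-tetramethyl-1,3,2-dioxaborolane), C=CB1OC(C)(C)C(C)(C)O1
Why: Suzuki–Miyaura cross-coupling of an aryl bromide with a vinylboronate, to which the hindered ketone and the methyl ethers should be inert.

Step 5
Reactants: 8 1-(3-ethenyl-2,5,6-trimethoxyphenyl)-3-phenylpropan-1-one
Product: 9 5-ethenyl-2-methoxy-3-(3-phenylpropanoyl)cyclohexa-2,5-diene-1,4-dione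
Conditions: (NH4)2Ce(NO3)6 (2.5 equiv), MeCN/H2O (2:1), 0 °C, short reaction time; extractive work-up, used at once
Reagents that add atoms: water, O
Why: Oxidative demethylation of a 1,4-dimethoxyarene to the para-quinone, in which water attacks the two para-related methoxy-bearing carbons of the arene radical cation and methanol is lost, while the third methoxy group has no para oxygen partner and should remain as the vinylogous ester of the quinone.

Step 6
Reactants: 9 5-ethenyl-2-methoxy-3-(3-phenylpropanoyl)cyclohexa-2,5-diene-1,4-dione; 10 acetone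
Product: 13 Flemistrictin D (1-(5,8-dihydroxy-7-methoxy-2,2-dimethyl-2H-chromen-6-yl)-3-phenylpropan-1-one), via cycloadduct 11 (not isolated), via ortho-quinone methide 12 (not isolated)
Conditions: Sc(OTf)3 (20 mol%), 4 Å MS, dry degassed acetone 10 as solvent (0.01 M in 9), rt, dark, Ar
Reagents that add atoms: none
Why: Proposed new method: vinylquinone 9 is an electron-poor diene (vinyl C3=C4 plus ring C4a=C8a) and Sc(OTf)3, chelated between the C5 carbonyl and the side-chain ketone on C6, should make the unsubstituted carbon C8a its most electrophilic site, so that the carbonyl oxygen of acetone attacks C8a and the scandium dienolate thus formed closes through its γ-carbon C3 onto the oxocarbenium carbon C2, which amounts to an asynchronous inverse-demand oxa-Diels–Alder reaction with a simple ketone as the 2π partner. The closest known reaction types are the Diels–Alder reaction of vinylquinones with alkenes, which ends in the same aromatising proton shifts, and the Lewis-acid-catalysed formal [4+2] annulation of aldehydes and ketones with donor–acceptor cyclobutanes, where the carbonyl oxygen is also the nucleophile and an enolate closes on the oxocarbenium ion. The pyran ring closes as a [4+2] cycloaddition, in its stepwise limit a 6-endo-trig attack of the dienolate carbon on the C2=O1 oxocarbenium bond. Cycloadduct 11 should aromatise under the same conditions by enolisation of C8a–H to ortho-quinone methide 12 and a 1,5-hydrogen shift from C3 to the C5 oxygen, which gives the 5,8-hydroquinone and the C3=C4 bond with no change of oxidation level and no protecting group. No stereocentre is formed in the product, the one at C8a of 11 being lost on aromatisation. The step needs oxygen-to-C8a and carbon-to-C3 regiochemistry, which the chelate and the fact that C8a is the only unsubstituted quinone carbon should secure, and it needs cycloaddition to outrun dimerisation of 9, for which acetone as solvent at high dilution and exclusion of light are chosen.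

**Compound list**

1 | 1,2,4-trimethoxybenzene | COc1ccc(OC)c(OC)c1 | starting material
2 | 3-phenylpropanal | O=CCCc1ccccc1 | starting material
3 | (2,3,6-trimethoxyphenyl)lithium | [Li]c1c(OC)ccc(OC)c1OC | intermediate
4 | lithium 3-phenyl-1-(2,3,6-trimethoxyphenyl)propan-1-olate (racemic) | [Li+].[O-]C(CCc1ccccc1)c1c(OC)ccc(OC)c1OC | intermediate
5 | 3-phenyl-1-(2,3,6-trimethoxyphenyl)propan-1-ol (racemic) | OC(CCc1ccccc1)c1c(OC)ccc(OC)c1OC | intermediate
6 | 3-phenyl-1-(2,3,6-trimethoxyphenyl)propan-1-one | O=C(CCc1ccccc1)c1c(OC)ccc(OC)c1OC | intermediate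
7 | 1-(3-bromo-2,5,6-trimethoxyphenyl)-3-phenylpropan-1-one | O=C(CCc1ccccc1)c1c(OC)c(Br)cc(OC)c1OC | intermediate
8 | 1-(3-ethenyl-2,5,6-trimethoxyphenyl)-3-phenylpropan-1-one | O=C(CCc1ccccc1)c1c(OC)c(C=C)cc(OC)c1OC | intermediate
9 | 5-ethenyl-2-methoxy-3-(3-phenylpropanoyl)cyclohexa-2,5-diene-1,4-dione | O=C(CCc1ccccc1)C1=C(OC)C(=O)C=C(C=C)C1=O | intermediate
10 | acetone | CC(C)=O | starting material
11 | 7-methoxy-2,2-dimethyl-6-(3-phenylpropanoyl)-3,8a-dihydro-2H-chromene-5,8-dione (racemic cycloadduct) | COC1=C(C(=O)CCc2ccccc2)C(=O)C2=CCC(C)(C)OC2C1=O | intermediate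
12 | 8-hydroxy-7-methoxy-2,2-dimethyl-6-(3-phenylpropanoyl)-2,3-dihydro-5H-chromen-5-one (ortho-quinone methide) | COC1=C(C(=O)CCc2ccccc2)C(=O)C2=CCC(C)(C)OC2=C1O | intermediate
13 | Flemistrictin D, 1-(5,8-dihydroxy-7-methoxy-2,2-dimethyl-2H-chromen-6-yl)-3-phenylpropan-1-one | COc1c(O)c2c(c(O)c1C(=O)CCc1ccccc1)C=CC(C)(C)O2 | target

**Count and risks**

Total step count: 6. Longest linear sequence: 6 steps (1 to 13).

Steps most likely to fail:

Step 6 (proposed cycloaddition). The acetone oxygen may be too weak a nucleophile. Dimerisation of 9, carbon attack by the enol of acetone, or addition of the oxygen at the vinyl terminus (isochromene regiochemistry) could then take over. Redox exchange between the product hydroquinone and unreacted quinone is a further loss channel, which a reductive wash with aqueous Na2S2O4 should correct. The fallback uses known reactions and runs from 7 to 13.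
- Sonogashira coupling of 7 with 2-methylbut-3-yn-2-ol (Pd(PPh3)2Cl2, CuI, Et3N, 70 °C) should give the alkynol 1-[3-(3-hydroxy-3-methylbut-1-yn-1-yl)-2,5,6-trimethoxyphenyl]-3-phenylpropan-1-one F1.
- Semihydrogenation over Pd/CaCO3 poisoned with Pb(OAc)2 and quinoline (H2, EtOAc) should give the alkenol 1-{3-[(1Z)-3-hydroxy-3-methylbut-1-en-1-yl]-2,5,6-trimethoxyphenyl}-3-phenylpropan-1-one F2.
- Oxidative demethylation with (NH4)2Ce(NO3)6 in MeCN/H2O at 0 °C should give the quinone 5-[(1Z)-3-hydroxy-3-methylbut-1-en-1-yl]-2-methoxy-3-(3-phenylpropanoyl)cyclohexa-2,5-diene-1,4-dione F3.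
- In F3 the (Z)-alkene holds the tertiary hydroxyl next to the free ring carbon C8a. A 6-endo-trig oxa-Michael addition (spontaneous, or with catalytic camphorsulfonic acid in CH2Cl2) should give the keto tautomer 5-hydroxy-7-methoxy-2,2-dimethyl-6-(3-phenylpropanoyl)-2H-chromen-8(8aH)-one F4, which enolises to 13.
- In this variant the C2–C3 bond comes with the alkynol and the O1–C8a bond is made by an ordinary conjugate addition.

Step 5 (oxidation in the presence of the vinyl group). The arene radical cation may be intercepted at the vinyl group (addition of nitrate or water, oligomerisation) instead of at the methoxy-bearing carbons, or the vinylquinone may dimerise during the aqueous work-up. The fallback runs from 7 to 9 and oxidises before the vinyl group is present.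
- Treatment of 7 with (NH4)2Ce(NO3)6 in MeCN/H2O at 0 °C should give the bromoquinone 5-bromo-2-methoxy-3-(3-phenylpropanoyl)cyclohexa-2,5-diene-1,4-dione F5.
- Stille coupling of F5 with tributyl(vinyl)stannane (Pd2(dba)3, AsPh3, toluene, 50 °C) should give 9, which is taken into step 6 at once.

Step 1 (addition to an enolisable aldehyde). Proton transfer from the α-CH2 group of 3-phenylpropanal to the hindered aryllithium may compete with addition, returning 1 and aldol products. The fallback runs from 1 to 6 through a chalcone.
- Aryllithium 3, made from 1 as before, is added to (E)-cinnamaldehyde, which cannot enolise. This should give lithium (2E)-3-phenyl-1-(2,3,6-trimethoxyphenyl)prop-2-en-1-olate F6 and, after water, the allylic alcohol (2E)-3-phenyl-1-(2,3,6-trimethoxyphenyl)prop-2-en-1-ol F7.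
- MnO2 (CH2Cl2, rt) should oxidise F7 to the chalcone (2E)-3-phenyl-1-(2,3,6-trimethoxyphenyl)prop-2-en-1-one F8.
- Hydrogenation (H2, Pd/C, EtOAc, rt, stopped after one equivalent) should saturate the C=C bond and give 6.

**Further compounds**

F1 | step 6 | 1-[3-(3-hydroxy-3-methylbut-1-yn-1-yl)-2,5,6-trimethoxyphenyl]-3-phenylpropan-1-one | O=C(CCc1ccccc1)c1c(OC)c(C#CC(C)(C)O)cc(OC)c1OC
F2 | step 6 | 1-{3-[(1Z)-3-hydroxy-3-methylbut-1-en-1-yl]-2,5,6-trimethoxyphenyl}-3-phenylpropan-1-one | O=C(CCc1ccccc1)c1c(OC)c(/C=C\C(C)(C)O)cc(OC)c1OC
F3 | step 6 | 5-[(1Z)-3-hydroxy-3-methylbut-1-en-1-yl]-2-methoxy-3-(3-phenylpropanoyl)cyclohexa-2,5-diene-1,4-dione | O=C(CCc1ccccc1)C1=C(OC)C(=O)C=C(/C=C\C(C)(C)O)C1=O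
F4 | step 6 | 5-hydroxy-7-methoxy-2,2-dimethyl-6-(3-phenylpropanoyl)-2H-chromen-8(8aH)-one (racemic) | COC1=C(C(=O)CCc2ccccc2)C(O)=C2C=CC(C)(C)OC2C1=O
F5 | step 5 | 5-bromo-2-methoxy-3-(3-phenylpropanoyl)cyclohexa-2,5-diene-1,4-dione | O=C(CCc1ccccc1)C1=C(OC)C(=O)C=C(Br)C1=O
F6 | step 1 | lithium (2E)-3-phenyl-1-(2,3,6-trimethoxyphenyl)prop-2-en-1-olate (racemic) | [Li+].[O-]C(/C=C/c1ccccc1)c1c(OC)ccc(OC)c1OC
F7 | step 1 | (2E)-3-phenyl-1-(2,3,6-trimethoxyphenyl)prop-2-en-1-ol (racemic) | OC(/C=C/c1ccccc1)c1c(OC)ccc(OC)c1OC
F8 | step 1 | (2E)-3-phenyl-1-(2,3,6-trimethoxyphenyl)prop-2-en-1-one | O=C(/C=C/c1ccccc1)c1c(OC)ccc(OC)c1OC
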